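Rings A and B are the same (3S,5S)-quinate, antipodal to the natural acid, linked by an ester from C7 of ring A to O1 of ring B, so one monomer serves twice. The feature exploited is the 1,3-relation of the C1 carbinol and O3 in each cyclohexane, an aldol retron once C3 is a ketone, flanked by the trans C4–C5 diol, which is (R,R)-tartrate. Cutting C1–C2 gives an acyclic tert-butyl 2,6-dioxoheptanoate carrying that diol as a trans acetonide. Its methyl ketone, as the terminal (R)-proline enamine, attacks the keto ester carbonyl: one operation forms C1–C2, closes the carbocycle and sets C1.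

Key step: step 7

Remark (numbering): quinate locants are used throughout, open-chain compounds included. C1 is the carbinol or keto ester carbon, C7 its carboxyl carbon, C2 the methyl or methylene carbon, C3 the ketone or axial carbinol, C4 and C5 the tartrate carbons, C6 the other methylene. Primed locants belong to ring B.

Remark (stereochemistry): CIP analysis of the target gives 3S,5S in both rings. O1, O3 and O4 lie on one face, O5 and C7 on the other, and the caffeate sits on O5. The (4R,5R)-tartrate acetonide maps onto C4 and C5 without inversion.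

Remark (design): the ester is tert-butyl from the start.
- It resists MeMgBr, aminolysis by the catalyst and closure of O5 on C7.
- It reinforces the equatorial preference at C1.
- It can be removed either by silyl triflate (ring A) or by acid at the very end (ring B), which a simple alkyl ester next to two caffeates could not.

The batch of 19 is divided between steps 13 and 14.

Step 1
Reactants: 1 dimethyl (4R,5R)-2,2-dimethyl-1,3-dioxolane-4,5-dicarboxylate (dimethyl 2,3-O-isopropylidene-L-tartrate)
Product: 2 methyl (4R,5S)-5-(hydroxymethyl)-2,2-dimethyl-1,3-dioxolane-4-carboxylate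
Conditions: NaBH4 (0.6 equiv), MeOH, 0 °C to rt
Reagents that add atoms: none
Why: Borohydride reduction of an alpha-alkoxy-activated ester; with a deficit of hydride the C2-symmetric diester is desymmetrised statistically (either ester gives the same product), the over-reduced diol is washed out with water, and no stereocenter is touched.

Step 2
Reactants: 2 methyl (4R,5S)-5-(hydroxymethyl)-2,2-dimethyl-1,3-dioxolane-4-carboxylate
Product: 3 methyl (4R,5S)-2,2-dimethyl-5-{[(trifluoromethyl)sulfonyl]oxymethyl}-1,3-dioxolane-4-carboxylate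
Conditions: Tf2O (1.1 equiv), 2,6-lutidine (1.5 equiv), CH2Cl2, −78 to −30 °C; cold aqueous wash, used at once
Reagents that add atoms: triflic anhydride O=S(=O)(OS(=O)(=O)C(F)(F)F)C(F)(F)F
Why: O-Sulfonylation of the primary alcohol; the beta-branched, beta-oxygenated C6 is sluggish in SN2 reactions as a halide, so the much better triflate leaving group is chosen, and such beta-alkoxy primary triflates survive a cold work-up.

Step 3
Reactants: 4 1,3-dithiane
Product: 6 tert-butyl 1,3-dithiane-2-carboxylate, via 2-lithio-1,3-dithiane 5 (not isolated)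
Conditions: n-BuLi (1.05 equiv), THF, −30 °C; cannulated into Boc2O (1.5 equiv), THF, −78 °C; aq NH4Cl
Reagents that add atoms: di-tert-butyl dicarbonate CC(C)(C)OC(=O)OC(=O)OC(C)(C)C
Why: Corey–Seebach lithiation followed by C-acylation with Boc2O; inverse addition into excess electrophile keeps the more acidic product from quenching unreacted 5.

Step 4
Reactants: 6 tert-butyl 1,3-dithiane-2-carboxylate; 3 methyl (4R,5S)-2,2-dimethyl-5-{[(trifluoromethyl)sulfonyl]oxymethyl}-1,3-dioxolane-4-carboxylate
Product: 8 tert-butyl 2-{[(4S,5R)-5-(methoxycarbonyl)-2,2-dimethyl-1,3-dioxolan-4-yl]methyl}-1,3-dithiane-2-carboxylate, via sodium enolate 7 (not isolated)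
Conditions: 6 (1.2 equiv), NaN(SiMe3)2 (1.15 equiv), THF/DMPU, −78 °C; then 3, −78 to 0 °C
Reagents that add atoms: none
Why: SN2 alkylation of a soft, ester-stabilised dithiane carbanion (a glyoxylate acyl-anion equivalent) forms C6–C1; the anion is too weak a base to enolise the methyl ester or expel O5, and C5 is not the reacting carbon, so its configuration is kept.

Step 5
Reactants: 8 tert-butyl 2-{[(4S,5R)-5-(methoxycarbonyl)-2,2-dimethyl-1,3-dioxolan-4-yl]methyl}-1,3-dithiane-2-carboxylate
Product: 10 tert-butyl 2-{[(4S,5R)-5-acetyl-2,2-dimethyl-1,3-dioxolan-4-yl]methyl}-1,3-dithiane-2-carboxylate, via Weinreb amide 9 (not isolated)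
Conditions: MeNH(OMe)·HCl (1.5 equiv), i-PrMgCl (3.0 equiv), THF, −20 °C; then MeMgBr (2.5 equiv), −20 to 0 °C; aq NH4Cl
Reagents that add atoms: methylmagnesium bromide C[Mg]Br
Why: Weinreb ketone synthesis run in one flask; the magnesium amide attacks only the unhindered methyl ester, chelation lets MeMgBr add just once, the tert-butyl ester on the quaternary dithiane carbon is inert below 0 °C, and the trans dioxolane is the stable arrangement at C4.

Step 6
Reactants: 10 tert-butyl 2-{[(4S,5R)-5-acetyl-2,2-dimethyl-1,3-dioxolan-4-yl]methyl}-1,3-dithiane-2-carboxylate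
Product: 11 tert-butyl (4S,5R)-4,5-dihydroxy-4,5-O-isopropylidene-2,6-dioxoheptanoate
Conditions: PhI(OCOCF3)2 (1.5 equiv), NaHCO3 (4 equiv), MeCN/H2O 9:1, 0 °C, 20 min; used promptly
Reagents that add atoms: water O
Why: Oxidative dethioacetalisation with a hypervalent iodine reagent (S-oxidation, then hydrolysis) unveils the C1 ketone within minutes; solid NaHCO3 takes up CF3CO2H, so acetonide and tert-butyl ester survive and the sensitive beta-alkoxy keto ester is not left in acid or base.

Step 7
Reactants: 11 tert-butyl (4S,5R)-4,5-dihydroxy-4,5-O-isopropylidene-2,6-dioxoheptanoate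
Product: 13 tert-butyl ent-3-dehydroquinate 4,5-acetonide (1S,4R,5S), via proline enamine 12 (not isolated)
Conditions: (R)-proline (30 mol %), DMSO (0.05 M), rt
Reagents that add atoms: none
Why: (R)-Proline condenses with the C3 methyl ketone to the less substituted enamine 12, whose terminal carbon C2 adds to the strongly electrophilic C1 keto ester carbonyl while the proline CO2H protonates the developing alkoxide, and hydrolysis then releases 13 and the catalyst. The closest known reactions are the Hajos–Parrish type intramolecular enamine aldol of a methyl ketone and the proline-catalysed addition of methyl ketones to alpha-keto esters. The carbocycle closes in the favoured 6-(enolendo)-exo-trig mode, because both enamine carbons C2 and C3 become ring members. C1 is set by the chair transition state: the trans-fused dioxolane allows only the chair with O4 and O5 equatorial, the bulky CO2t-Bu takes the equatorial site anti to C3, and the carbonyl oxygen sits axial, synclinal to the enamine nitrogen, which places O1 cis to O4 (1S); (R)-proline is the matched antipode because its anti enamine holds the CO2H on that same face, and aldol reversibility drains any C1 epimer toward the equatorial ester. The step needs enamine formation at CH3 rather than C4 and no loss of O5 or O1: allylic strain disfavours a C3=C4 enamine, the C5–O5 bond is tied back in the dioxolane nearly orthogonal to such a pi system, the tert-butyl ester blocks aminolysis, and this weakly acidic catalyst at room temperature normally stops at the ketol.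

Step 8
Reactants: 13 tert-butyl ent-3-dehydroquinate 4,5-acetonide
Product: 14 tert-butyl 4,5-O-isopropylidene-ent-quinate (3S,5S; O3 axial and cis to O1 and O4)
Conditions: LiBH(s-Bu)3 (2.5 equiv), THF, −78 °C; MeOH, aq NH4Cl
Reagents that add atoms: none
Why: Diastereoselective ketone reduction by a bulky trialkylborohydride; in the locked trans-fused chair the axial O1 and H5 shield the axial trajectory, so hydride arrives equatorially and gives the axial (3S) alcohol, while ester and acetonide are inert at −78 °C and reduction outruns retro-aldol.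

Step 9
Reactants: 14 tert-butyl 4,5-O-isopropylidene-ent-quinate
Product: 15 tert-butyl 3,4-O-isopropylidene-ent-quinate (O1–H and O5–H free)
Conditions: camphor-10-sulfonic acid (10 mol %), dry acetone, rt
Reagents that add atoms: none
Why: Acid-catalysed acetal equilibration under thermodynamic control; the strained trans-fused 4,5-dioxolane re-closes on the cis O3/O4 pair, the usual resting state of quinate acetonides, which frees O5–H, and catalytic acid at room temperature spares the tert-butyl ester, whose bulk also holds back lactonisation.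

Step 10
Reactants: 16 caffeic acid
Product: 17 allyl (E)-3-[3,4-bis(allyloxy)phenyl]prop-2-enoate
Conditions: allyl bromide (3.6 equiv), K2CO3 (4 equiv), DMF, rt to 50 °C
Reagents that add atoms: allyl bromide C=CCBr
Why: Williamson ether synthesis plus carboxylate alkylation; allyl ethers withstand silyl triflate, lithium alkoxide and DMAP and later leave under neutral palladium catalysis without touching the cinnamate alkene.

Step 11
Reactants: 17 allyl (E)-3-[3,4-bis(allyloxy)phenyl]prop-2-enoate
Product: 18 (E)-3-[3,4-bis(allyloxy)phenyl]prop-2-enoic acid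
Conditions: NaOH (2 M aq), THF/MeOH, rt; then 1 M HCl
Reagents that add atoms: sodium hydroxide [Na+].[OH-]
Why: Saponification of the only ester; aryl allyl ethers and the E alkene are inert to hydroxide.

Step 12
Reactants: 15 tert-butyl 3,4-O-isopropylidene-ent-quinate; 18 (E)-3-[3,4-bis(allyloxy)phenyl]prop-2-enoic acid
Product: 19 tert-butyl 5-O-[(E)-3,4-bis(allyloxy)cinnamoyl]-3,4-O-isopropylidene-ent-quinate (O1–H free; ring B unit)
Conditions: 18 (1.2 equiv), EDC·HCl (1.4 equiv), DMAP (0.3 equiv), CH2Cl2, 0 °C to rt
Reagents that add atoms: none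
Why: Steglich esterification; the secondary equatorial O5–H reacts while the tertiary O1–H next to the tert-butyl ester does not under these mild conditions, the usual selectivity of quinate 3,4-acetonides.

Step 13
Reactants: 19 tert-butyl 5-O-[(E)-3,4-bis(allyloxy)cinnamoyl]-3,4-O-isopropylidene-ent-quinate
Product: 21 5-O-[(E)-3,4-bis(allyloxy)cinnamoyl]-3,4-O-isopropylidene-1-O-triethylsilyl-ent-quinic acid (ring A unit), via bis-TES derivative 20 (not isolated)
Conditions: Et3SiOTf (3.5 equiv), 2,6-lutidine (5 equiv), CH2Cl2, 0 °C to rt; then pH 5 buffer/THF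
Reagents that add atoms: triethylsilyl triflate CC[Si](CC)(CC)OS(=O)(=O)C(F)(F)F
Why: Silyl triflate-mediated dealkylation of a tert-butyl ester (carbonyl O-silylation, loss of 2-methylpropene) runs alongside silylation of the tertiary O1–H; the cleavage is insensitive to crowding at C1, the cinnamate, allyl ethers and ring-fused ketal tolerate the buffered reagent, and water in the work-up cleaves only the labile silyl ester of 20.

Step 14
Reactants: 21 5-O-[(E)-3,4-bis(allyloxy)cinnamoyl]-3,4-O-isopropylidene-1-O-triethylsilyl-ent-quinic acid; 19 tert-butyl 5-O-[(E)-3,4-bis(allyloxy)cinnamoyl]-3,4-O-isopropylidene-ent-quinate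
Product: 24 protected dimer (C7 of ring A esterified by O1' of ring B; O1 TES; tert-butyl ester at C7'; two 3,4-acetonides; four aryl allyl ethers), via acid chloride 22 (not isolated), via lithium alkoxide 23 (not isolated)
Conditions: 21 (1.2 equiv), 1-chloro-N,N,2-trimethylprop-1-en-1-amine (1.2 equiv), CH2Cl2, 0 °C to rt, evaporate; 19, LiN(SiMe3)2 (1.05 equiv), THF, −78 °C; add 22 in THF, −78 °C to rt
Reagents that add atoms: none
Why: Acylation of a lithium tertiary alkoxide by an acid chloride made under neutral conditions is the standard answer to doubly hindered ester bonds; 22 has no alpha hydrogen (no ketene), O1'–H is the only acidic site of 19, and O1' cannot reach its own O5' ester because the two are trans, so C7–O1' forms with both quaternary centers untouched.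

Step 15
Reactants: 24 protected dimer
Product: 25 dimer with both catechols free (O1 TES, C7' tert-butyl ester and two acetonides retained)
Conditions: Pd(PPh3)4 (10 mol %), morpholine (10 equiv), THF, rt, argon
Reagents that add atoms: none
Why: Tsuji–Trost allyl transfer; zerovalent palladium ionises the four aryl allyl ethers and morpholine traps the allyl units, while the conjugated alkenes, esters, silyl ether and ketals are inert and the acetonides still block any acyl migration from O5.

Step 16
Reactants: 25 dimer with both catechols free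
Product: 26 CNP0107948.2 (target)
Conditions: CF3CO2H/CH2Cl2/H2O (10:10:1), 0 °C to rt; reversed-phase chromatography
Reagents that add atoms: none
Why: Global acidolysis removes the tert-butyl ester (loss of 2-methylpropene), both ketals and the silyl ether. The two cinnamates and the C7–O1' ester, whose tertiary carbon is deactivated toward ionisation by the adjacent carboxyl, are stable to aqueous acid at room temperature, where O5 to O4 acyl migration is also slow.

Compound list
1 | dimethyl (4R,5R)-2,2-dimethyl-1,3-dioxolane-4,5-dicarboxylate | COC(=O)[C@@H]1OC(C)(C)O[C@H]1C(=O)OC | starting material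
2 | methyl (4R,5S)-5-(hydroxymethyl)-2,2-dimethyl-1,3-dioxolane-4-carboxylate | COC(=O)[C@@H]1OC(C)(C)O[C@H]1CO | intermediate
3 | methyl (4R,5S)-2,2-dimethyl-5-{[(trifluoromethyl)sulfonyl]oxymethyl}-1,3-dioxolane-4-carboxylate | COC(=O)[C@@H]1OC(C)(C)O[C@H]1COS(=O)(=O)C(F)(F)F | intermediate
4 | 1,3-dithiane | C1CSCSC1 | starting material
5 | 2-lithio-1,3-dithiane | [Li]C1SCCCS1 | intermediate
6 | tert-butyl 1,3-dithiane-2-carboxylate | CC(C)(C)OC(=O)C1SCCCS1 | intermediate
7 | sodium enolate of 6 | [Na+].CC(C)(C)OC(=O)[C-]1SCCCS1 | intermediate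
8 | tert-butyl 2-{[(4S,5R)-5-(methoxycarbonyl)-2,2-dimethyl-1,3-dioxolan-4-yl]methyl}-1,3-dithiane-2-carboxylate | COC(=O)[C@@H]1OC(C)(C)O[C@H]1CC2(C(=O)OC(C)(C)C)SCCCS2 | intermediate
9 | Weinreb amide, tert-butyl 2-{[(4S,5R)-5-[methoxy(methyl)carbamoyl]-2,2-dimethyl-1,3-dioxolan-4-yl]methyl}-1,3-dithiane-2-carboxylate | CON(C)C(=O)[C@@H]1OC(C)(C)O[C@H]1CC2(C(=O)OC(C)(C)C)SCCCS2 | intermediate
10 | tert-butyl 2-{[(4S,5R)-5-acetyl-2,2-dimethyl-1,3-dioxolan-4-yl]methyl}-1,3-dithiane-2-carboxylate | CC(=O)[C@@H]1OC(C)(C)O[C@H]1CC2(C(=O)OC(C)(C)C)SCCCS2 | intermediate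
11 | tert-butyl (4S,5R)-4,5-dihydroxy-4,5-O-isopropylidene-2,6-dioxoheptanoate | CC(=O)[C@@H]1OC(C)(C)O[C@H]1CC(=O)C(=O)OC(C)(C)C | intermediate
12 | (R)-proline enamine of 11 (C2=C3) | C=C(N1CCC[C@@H]1C(=O)O)[C@@H]2OC(C)(C)O[C@H]2CC(=O)C(=O)OC(C)(C)C | intermediate
13 | tert-butyl ent-3-dehydroquinate 4,5-acetonide (1S,4R,5S) | CC1(C)O[C@H]2C[C@@](O)(C(=O)OC(C)(C)C)CC(=O)[C@@H]2O1 | intermediate
14 | tert-butyl 4,5-O-isopropylidene-ent-quinate (3S,5S) | CC1(C)O[C@H]2C[C@@](O)(C(=O)OC(C)(C)C)C[C@H](O)[C@@H]2O1 | intermediate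
15 | tert-butyl 3,4-O-isopropylidene-ent-quinate (3S,5S) | O[C@H]1C[C@@](O)(C(=O)OC(C)(C)C)C[C@@H]2OC(C)(C)O[C@H]12 | intermediate
16 | caffeic acid | O=C(O)/C=C/c1ccc(O)c(O)c1 | starting material
17 | allyl (E)-3-[3,4-bis(allyloxy)phenyl]prop-2-enoate | C=CCOC(=O)/C=C/c1ccc(OCC=C)c(OCC=C)c1 | intermediate
18 | (E)-3-[3,4-bis(allyloxy)phenyl]prop-2-enoic acid | O=C(O)/C=C/c1ccc(OCC=C)c(OCC=C)c1 | intermediate
19 | tert-butyl 5-O-[(E)-3,4-bis(allyloxy)cinnamoyl]-3,4-O-isopropylidene-ent-quinate | O=C(/C=C/c1ccc(OCC=C)c(OCC=C)c1)O[C@H]2C[C@@](O)(C(=O)OC(C)(C)C)C[C@@H]3OC(C)(C)O[C@H]23 | intermediate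
20 | bis-TES derivative (O1 triethylsilyl ether, C7 triethylsilyl ester) | O=C(/C=C/c1ccc(OCC=C)c(OCC=C)c1)O[C@H]2C[C@@](O[Si](CC)(CC)CC)(C(=O)O[Si](CC)(CC)CC)C[C@@H]3OC(C)(C)O[C@H]23 | intermediate
21 | 5-O-[(E)-3,4-bis(allyloxy)cinnamoyl]-3,4-O-isopropylidene-1-O-triethylsilyl-ent-quinic acid | O=C(/C=C/c1ccc(OCC=C)c(OCC=C)c1)O[C@H]2C[C@@](O[Si](CC)(CC)CC)(C(=O)O)C[C@@H]3OC(C)(C)O[C@H]23 | intermediate
22 | acid chloride of 21 | O=C(/C=C/c1ccc(OCC=C)c(OCC=C)c1)O[C@H]2C[C@@](O[Si](CC)(CC)CC)(C(=O)Cl)C[C@@H]3OC(C)(C)O[C@H]23 | intermediate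
23 | lithium O1' alkoxide of 19 | O=C(/C=C/c1ccc(OCC=C)c(OCC=C)c1)O[C@H]2C[C@@]([O-])(C(=O)OC(C)(C)C)C[C@@H]3OC(C)(C)O[C@H]23.[Li+] | intermediate
24 | protected dimer | O=C(/C=C/c1ccc(OCC=C)c(OCC=C)c1)O[C@H]2C[C@@](O[Si](CC)(CC)CC)(C(=O)O[C@@]4(C(=O)OC(C)(C)C)C[C@H](OC(=O)/C=C/c5ccc(OCC=C)c(OCC=C)c5)[C@H]6OC(C)(C)O[C@H]6C4)C[C@@H]3OC(C)(C)O[C@H]23 | intermediate
25 | dimer with free catechols | O=C(/C=C/c1ccc(O)c(O)c1)O[C@H]2C[C@@](O[Si](CC)(CC)CC)(C(=O)O[C@@]4(C(=O)OC(C)(C)C)C[C@H](OC(=O)/C=C/c5ccc(O)c(O)c5)[C@H]6OC(C)(C)O[C@H]6C4)C[C@@H]3OC(C)(C)O[C@H]23 | intermediate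
26 | CNP0107948.2 | O=C(/C=C/c1ccc(O)c(O)c1)O[C@H]1C[C@@](O)(C(=O)O[C@@]2(C(=O)O)C[C@H](OC(=O)/C=C/c3ccc(O)c(O)c3)[C@@H](O)[C@@H](O)C2)C[C@H](O)[C@@H]1O | target

Total step count: 16. Longest linear sequence: 13 steps (1, 2, 4–9, 12–16).

Steps most likely to fail

Step 7. The amine may engage the more electrophilic C1 carbonyl instead of C3, and enolisation toward C6 can then expel O5. The ketol may also dehydrate across C1–C2, or the chair preference at C1 may be incomplete. The fallback replaces the enamine by a neutral alkene as the C2 nucleophile, so that no amine or base ever meets the keto ester. It sets out from 10.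
- Wittig methylenation (Ph3P=CH2, THF, −78 to 0 °C) should give isopropenyl dithiane F1.
- Alkylative, non-oxidative dethioacetalisation (MeI, CaCO3, MeCN/H2O, 40 °C) should give olefinic keto ester F2.
- A Lewis acid-catalysed intramolecular carbonyl-ene reaction (Cu(OTf)2 10 mol %, CH2Cl2, rt) follows, in which the =CH2 terminus bonds to C1 while a methyl hydrogen passes to O1. Through the same trans-fused chair it should give 3-methylene carbocycle F3.
- Ozonolysis (O3, CH2Cl2/MeOH, −78 °C, then Me2S) comes back to the route at 13.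

Step 14. Acyl transfer between two fully substituted centers may be too slow, which leaves time for alkoxide-induced ester exchange and for loss of the acid chloride on work-up. The fallback changes the acceptor: O5' and C7' are tied together as a lactone, which exposes O1'–H at a bridgehead, where acylation of quinides is routine. It sets out from 15.
- TsOH·H2O (cat.) in refluxing toluene should give ent-quinide acetonide F4.
- Acylation by 22 (DMAP, pyridine, CH2Cl2, rt to 40 °C) should give acyl lactone F5.
- LiOH (1.05 equiv, THF/H2O, 0 °C) should open only the strained, alpha-acyloxy-activated lactone, to hydroxy acid F6.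
- O-tert-Butyl-N,N'-diisopropylisourea (CH2Cl2, rt) should give hydroxy tert-butyl ester F7.
- Steglich esterification of O5'–H with 18, as in step 12, comes back to the route at 24.

Step 13. The prolonged exposure to silyl triflate that the ester cleavage needs may also open the 3,4-acetonide. The fallback separates the two events and sets out from 19.
- CF3CO2H/CH2Cl2/H2O strips the tert-butyl ester and the ketal together, to triol acid F8.
- Acetone, 2,2-dimethoxypropane and camphor-10-sulfonic acid (cat.) at rt restore the cis ketal in acetonide acid F9. No lactone can form because O5 is acylated.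
- A short silylation (Et3SiOTf 2.5 equiv, 2,6-lutidine, CH2Cl2, −78 to 0 °C) passes through 20.
- The work-up of step 13 comes back to the route at 21.

Further compounds
F1 | step 7 | isopropenyl dithiane (C3 methylene analogue of 10) | C=C(C)[C@@H]1OC(C)(C)O[C@H]1CC2(C(=O)OC(C)(C)C)SCCCS2
F2 | step 7 | olefinic keto ester (C3 methylene analogue of 11) | C=C(C)[C@@H]1OC(C)(C)O[C@H]1CC(=O)C(=O)OC(C)(C)C
F3 | step 7 | 3-methylene carbocycle (C3 methylene analogue of 13) | CC1(C)O[C@H]2C[C@@](O)(C(=O)OC(C)(C)C)CC(=C)[C@@H]2O1
F4 | step 14 | ent-quinide acetonide (3,4-O-isopropylidene-ent-quinic acid 1,5-lactone) | O=C1O[C@H]2C[C@]1(O)C[C@@H]3OC(C)(C)O[C@H]23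
F5 | step 14 | acyl lactone (F4 acylated at O1' by 22) | O=C1O[C@H]2C[C@]1(OC(=O)[C@]4(O[Si](CC)(CC)CC)C[C@H](OC(=O)/C=C/c5ccc(OCC=C)c(OCC=C)c5)[C@H]6OC(C)(C)O[C@H]6C4)C[C@@H]3OC(C)(C)O[C@H]23
F6 | step 14 | hydroxy acid (ring B with free C7' acid and O5'–H) | O=C(/C=C/c1ccc(OCC=C)c(OCC=C)c1)O[C@H]2C[C@@](O[Si](CC)(CC)CC)(C(=O)O[C@@]4(C(=O)O)C[C@H](O)[C@H]6OC(C)(C)O[C@H]6C4)C[C@@H]3OC(C)(C)O[C@H]23
F7 | step 14 | hydroxy tert-butyl ester (ring B with C7' tert-butyl ester and O5'–H) | O=C(/C=C/c1ccc(OCC=C)c(OCC=C)c1)O[C@H]2C[C@@](O[Si](CC)(CC)CC)(C(=O)O[C@@]4(C(=O)OC(C)(C)C)C[C@H](O)[C@H]6OC(C)(C)O[C@H]6C4)C[C@@H]3OC(C)(C)O[C@H]23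
F8 | step 13 | triol acid (5-O-[(E)-3,4-bis(allyloxy)cinnamoyl]-ent-quinic acid) | O=C(/C=C/c1ccc(OCC=C)c(OCC=C)c1)O[C@H]2C[C@@](O)(C(=O)O)C[C@H](O)[C@@H]2O
F9 | step 13 | acetonide acid (3,4-O-isopropylidene derivative of F8) | O=C(/C=C/c1ccc(OCC=C)c(OCC=C)c1)O[C@H]2C[C@@](O)(C(=O)O)C[C@@H]3OC(C)(C)O[C@H]23
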